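**Assumption:** the SMILES is read as (1S,3S,7E,9Z)-3-hydroxy-3,7-dimethyl-10-(propan-2-yl)cyclodeca-7,9-dien-1-yl 4-hydroxybenzoate, with the ester oxygen and the tertiary hydroxyl on the same ring face. The locants C1 (ester carbon) to C10 (isopropyl-bearing carbon) are used for ring and chain intermediates alike.

**Retrosynthetic overview**
1. Target 22 ⇐ trienyl ester 18: the C3–O bond is made last by an ester-relayed Markovnikov hydration of C2=C3 (new method), which places the C3 oxygen cis to the C1 oxygen.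
2. 18 ⇐ (S)-trienol 16 + 4-acetoxybenzoyl chloride; 16 ⇐ trienone 15 (CBS reduction) ⇐ racemic trienol 14.
3. 14 ⇐ acyclic iodo trienal 12 by Nozaki–Hiyama–Kishi closure of C1–C10; the ten-membered carbocycle is the only ring formed.
4. 12 ⇐ symmetric dialdehyde 6 (one-sided Z-selective iodo-olefination) ⇐ diol 5 ⇐ hepta-1,6-diyne (double carboalumination sets both E alkenes).

**Route**

Step 1
Reactants: 1 hepta-1,6-diyne; 2 trimethylaluminium; 3 paraformaldehyde
Product: 5 (2E,7E)-3,7-dimethylnona-2,7-diene-1,9-diol, via bis(alkenyl)alane 4 (not isolated)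
Conditions: Me3Al (4.5 equiv), Cp2ZrCl2 (0.4 equiv), CH2Cl2, 0 °C to rt; n-BuLi, THF, −30 °C; (CH2O)n, rt; aqueous work-up
Reagents that add atoms: trimethylaluminium C[Al](C)C; paraformaldehyde (formaldehyde unit) C=O
Why: Negishi zirconium-catalysed carboalumination adds methyl and aluminium syn across each terminal alkyne (methyl to the internal carbon), and the derived alanates are hydroxymethylated with retention, which fixes both E trisubstituted alkenes.

Step 2
Reactants: 5 (2E,7E)-3,7-dimethylnona-2,7-diene-1,9-diol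
Product: 6 (2E,7E)-3,7-dimethylnona-2,7-dienedial
Conditions: MnO2 (20 equiv), CH2Cl2, rt
Reagents that add atoms: none
Why: allylic alcohol oxidation with MnO2 stops at the enal and does not disturb the E geometry.

Step 3
Reactants: 6 (2E,7E)-3,7-dimethylnona-2,7-dienedial; 7 (2-methylpropyl)triphenylphosphonium bromide; 8 iodine
Product: 12 (2E,7E,9Z)-10-iodo-3,7,11-trimethyldodeca-2,7,9-trienal, via ylide 9 (not isolated), via iodophosphonium iodide 10 (not isolated), via iodo ylide 11 (not isolated)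
Conditions: 7, n-BuLi, THF, 0 °C; I2, −78 °C; NaN(SiMe3)2, −20 °C; then 6 (3 equiv), −78 to −20 °C (unreacted 6 recovered)
Reagents that add atoms: (2-methylpropyl)triphenylphosphonium bromide CC(C)C[P+](c1ccccc1)(c1ccccc1)c1ccccc1.[Br-]; iodine II
Why: Stork–Zhao-type Wittig olefination with an α-iodo ylide puts iodine cis to the aldehyde-derived chain (9Z), and the excess of dialdehyde confines the reaction to one terminus.

Step 4
Reactants: 12 (2E,7E,9Z)-10-iodo-3,7,11-trimethyldodeca-2,7,9-trienal
Product: 14 rac-(2E,7E,9Z)-3,7-dimethyl-10-(propan-2-yl)cyclodeca-2,7,9-trien-1-ol, via alkenylchromium dichloride 13 (not isolated)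
Conditions: CrCl2 (8 equiv), NiCl2 (2 mol%), DMSO/THF, rt, syringe-pump addition of 12 to 3 mM; aqueous work-up
Reagents that add atoms: none
Why: intramolecular Nozaki–Hiyama–Kishi reaction, in which the alkenyl iodide becomes an alkenylchromium species with retention of the Z geometry and adds only to the aldehyde, closing the ring at C1–C10; C1 is formed racemic and is corrected in steps 5 and 6.

Step 5
Reactants: 14 rac-(2E,7E,9Z)-3,7-dimethyl-10-(propan-2-yl)cyclodeca-2,7,9-trien-1-ol
Product: 15 (2E,7E,9Z)-3,7-dimethyl-10-(propan-2-yl)cyclodeca-2,7,9-trien-1-one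
Conditions: MnO2 (30 equiv), CH2Cl2, rt
Reagents that add atoms: none
Why: neutral MnO2 oxidation of the doubly allylic alcohol gives the cross-conjugated ketone without acid that could ionise the substrate.

Step 6
Reactants: 15 (2E,7E,9Z)-3,7-dimethyl-10-(propan-2-yl)cyclodeca-2,7,9-trien-1-one
Product: 16 (1S,2E,7E,9Z)-3,7-dimethyl-10-(propan-2-yl)cyclodeca-2,7,9-trien-1-ol
Conditions: (R)-tetrahydro-1-methyl-3,3-diphenyl-1H,3H-pyrrolo[1,2-c][1,3,2]oxazaborole (0.3 equiv), catecholborane (1.8 equiv), toluene, −78 °C; aqueous work-up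
Reagents that add atoms: none
Why: Corey–Bakshi–Shibata reduction, with 1,2-hydride delivery inside the oxazaborolidine–borane–ketone complex and the α-isopropyl dienyl arm in the large-group position, gives the (S)-carbinol.

Step 7
Reactants: 16 (1S,2E,7E,9Z)-3,7-dimethyl-10-(propan-2-yl)cyclodeca-2,7,9-trien-1-ol; 17 4-acetoxybenzoyl chloride
Product: 18 (1S,2E,7E,9Z)-3,7-dimethyl-10-(propan-2-yl)cyclodeca-2,7,9-trien-1-yl 4-acetoxybenzoate
Conditions: 17 (1.5 equiv), Et3N (2 equiv), 4-(dimethylamino)pyridine (0.2 equiv), CH2Cl2, 0 °C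
Reagents that add atoms: 4-acetoxybenzoyl chloride CC(=O)Oc1ccc(cc1)C(Cl)=O
Why: nucleophilic acyl substitution at oxygen (4-(dimethylamino)pyridine-catalysed acylation) leaves C1 untouched, and the basic medium avoids ionisation of the doubly allylic ester.

Step 8
Reactants: 18 (1S,2E,7E,9Z)-3,7-dimethyl-10-(propan-2-yl)cyclodeca-2,7,9-trien-1-yl 4-acetoxybenzoate; 19 water
Product: 22 (1S,3S,7E,9Z)-3-hydroxy-3,7-dimethyl-10-(propan-2-yl)cyclodeca-7,9-dien-1-yl 4-hydroxybenzoate (CNP0130127.1), via dioxanylium triflate 20 (not isolated), via aryl acetate 21 (not isolated)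
Conditions: [N,N'-bis(3,5-di-tert-butylsalicylidene)-1,2-cyclohexanediaminato]cobalt (5 mol%), N-fluoro-2,4,6-trimethylpyridinium triflate (1.3 equiv), PhSiH3 (1.2 equiv), H2O (5 equiv), acetone, 0 °C; aqueous work-up; crude, K2CO3 (0.2 equiv), MeOH, 0 °C
Reagents that add atoms: water O
Why: Proposed new method: a trivalent cobalt hydride (from the divalent cobalt salen complex, the N-fluoropyridinium oxidant and the silane) transfers a hydrogen atom to C2 of the only isolated alkene (the diene termini C7 and C10 are fully substituted and its internal carbons would lose conjugation), the tertiary C3 radical is captured and oxidised to a tetravalent alkylcobalt, and this is displaced intramolecularly by the carbonyl oxygen of the C1 ester to give a bridged 1,3-dioxan-2-ylium ion that can form only with both C–O bonds on one ring face (C3 set as S), after which water opens the ion at its acyloxonium carbon and mild base moves the acyl group to the secondary oxygen and removes the phenolic acetate; the closest known reaction types are cobalt–salen hydrogen-atom-transfer/radical-polar-crossover cyclisations of alkenes carrying carbonate or carbamate groups and the Woodward–Prévost acyloxonium hydrolysis.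

**Compound list**

1 | hepta-1,6-diyne | C#CCCCC#C | starting material
2 | trimethylaluminium | C[Al](C)C | starting material
3 | paraformaldehyde (formaldehyde unit) | C=O | starting material
4 | [(1E,6E)-2,6-dimethylhepta-1,6-diene-1,7-diyl]bis(dimethylalane) | C[Al](C)/C=C(\C)CCC/C(C)=C/[Al](C)C | intermediate
5 | (2E,7E)-3,7-dimethylnona-2,7-diene-1,9-diol | OC/C=C(\C)CCC/C(C)=C/CO | intermediate
6 | (2E,7E)-3,7-dimethylnona-2,7-dienedial | O=C/C=C(\C)CCC/C(C)=C/C=O | intermediate
7 | (2-methylpropyl)triphenylphosphonium bromide | CC(C)C[P+](c1ccccc1)(c1ccccc1)c1ccccc1.[Br-] | starting material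
8 | iodine | II | starting material
9 | (2-methylpropylidene)triphenylphosphorane | CC(C)C=P(c1ccccc1)(c1ccccc1)c1ccccc1 | intermediate
10 | (1-iodo-2-methylpropyl)triphenylphosphonium iodide | CC(C)C(I)[P+](c1ccccc1)(c1ccccc1)c1ccccc1.[I-] | intermediate
11 | (1-iodo-2-methylpropylidene)triphenylphosphorane | CC(C)C(I)=P(c1ccccc1)(c1ccccc1)c1ccccc1 | intermediate
12 | (2E,7E,9Z)-10-iodo-3,7,11-trimethyldodeca-2,7,9-trienal | O=C/C=C(\C)CCC/C(C)=C/C=C(\I)C(C)C | intermediate
13 | alkenylchromium dichloride from 12 (CrCl2 unit in place of iodine, geometry retained) | O=C/C=C(\C)CCC/C(C)=C/C=C(\[Cr](Cl)Cl)C(C)C | intermediate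
14 | rac-(2E,7E,9Z)-3,7-dimethyl-10-(propan-2-yl)cyclodeca-2,7,9-trien-1-ol | C/C1=C\C=C(\C(C)C)C(O)/C=C(\C)CCC1 | intermediate
15 | (2E,7E,9Z)-3,7-dimethyl-10-(propan-2-yl)cyclodeca-2,7,9-trien-1-one | C/C1=C\C=C(\C(C)C)C(=O)/C=C(\C)CCC1 | intermediate
16 | (1S,2E,7E,9Z)-3,7-dimethyl-10-(propan-2-yl)cyclodeca-2,7,9-trien-1-ol | C/C1=C\C=C(\C(C)C)[C@@H](O)/C=C(\C)CCC1 | intermediate
17 | 4-acetoxybenzoyl chloride | CC(=O)Oc1ccc(cc1)C(Cl)=O | starting material
18 | (1S,2E,7E,9Z)-3,7-dimethyl-10-(propan-2-yl)cyclodeca-2,7,9-trien-1-yl 4-acetoxybenzoate | C/C1=C\C=C(\C(C)C)[C@@H](OC(=O)c2ccc(OC(C)=O)cc2)/C=C(\C)CCC1 | intermediate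
19 | water | O | starting material
20 | bridged 2-(4-acetoxyphenyl)-1,3-dioxan-2-ylium triflate (its two ring oxygens are the C1 and C3 oxygens, both on one face of the carbocycle; 1S,3S) | C/C1=C\C=C(\C(C)C)[C@@H]2C[C@](C)(CCC1)[O+]=C(c3ccc(OC(C)=O)cc3)O2.[O-]S(=O)(=O)C(F)(F)F | intermediate
21 | (1S,3S,7E,9Z)-3-hydroxy-3,7-dimethyl-10-(propan-2-yl)cyclodeca-7,9-dien-1-yl 4-acetoxybenzoate | C/C1=C\C=C(\C(C)C)[C@@H](OC(=O)c2ccc(OC(C)=O)cc2)C[C@@](C)(O)CCC1 | intermediate
22 | (1S,3S,7E,9Z)-3-hydroxy-3,7-dimethyl-10-(propan-2-yl)cyclodeca-7,9-dien-1-yl 4-hydroxybenzoate | C/C1=C\C=C(\C(C)C)[C@@H](OC(=O)c2ccc(O)cc2)C[C@@](C)(O)CCC1 | target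

**Totals:** 8 steps; longest linear sequence 8 steps (from hepta-1,6-diyne).

**Three steps most likely to fail**

Step 4 (macrocyclisation). The ring closes to a strained cyclodecatriene with two E and one Z alkene, so oligomerisation may win. The fallback sets out from dialdehyde 6. Lithiated diethyl (2-methylpropyl)phosphonate (1 equiv, −78 °C, 6 in excess) adds to one aldehyde to give the β-hydroxy phosphonate, diethyl [(5E,10E)-4-hydroxy-2,6,10-trimethyl-12-oxododeca-5,10-dien-3-yl]phosphonate F1. MnO2 oxidises its allylic carbinol to the β-keto phosphonate, diethyl [(5E,10E)-2,6,10-trimethyl-4,12-dioxododeca-5,10-dien-3-yl]phosphonate F2. LiCl/DBU in MeCN at high dilution then closes the ring by intramolecular Horner–Wadsworth–Emmons olefination of the remaining enal, where the ring allows only the 9Z alkene. This comes back to the route at trienone 15.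

Step 6 (asymmetric reduction). The two alkenyl arms of 15 may be discriminated poorly, and the sense of induction must be confirmed by Mosher ester analysis. The fallback sets out from racemic 14 and is a classical resolution. Esterification with (S)-2-methoxy-2-phenylacetic acid (dicyclohexylcarbodiimide, 4-(dimethylamino)pyridine) gives two diastereomers that are separated by chromatography. These are (1S,2E,7E,9Z)-3,7-dimethyl-10-(propan-2-yl)cyclodeca-2,7,9-trien-1-yl (2S)-2-methoxy-2-phenylacetate F3 and its (1R) diastereomer, (1R,2E,7E,9Z)-3,7-dimethyl-10-(propan-2-yl)cyclodeca-2,7,9-trien-1-yl (2S)-2-methoxy-2-phenylacetate F4, which is set aside. K2CO3/MeOH cleaves F3 and comes back to the route at 16.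

Step 8 (proposed new method). The risks are hydrogen-atom transfer to the diene, transannular capture of the C3 radical or cation by the diene, and ionisation of the dienylic C1–O bond of 20. The fallback uses known chemistry and sets out from 16. Hydroxyl-directed epoxidation of C2=C3 (VO(acac)2, t-BuOOH, CH2Cl2, 0 °C) gives the syn epoxy alcohol, (1R,2S,3S,7E,9Z)-2,3-epoxy-3,7-dimethyl-10-(propan-2-yl)cyclodeca-7,9-dien-1-ol F5; allylic 1,3-strain from the methyl cis on C3 favours this isomer. Alkoxide-directed hydride delivery to C2 (NaAlH2(OCH2CH2OMe)2, THF, 0 °C) opens it to the cis diol, (1S,3S,7E,9Z)-3,7-dimethyl-10-(propan-2-yl)cyclodeca-7,9-diene-1,3-diol F6. Acylation of the secondary hydroxyl alone with 17 (Et3N, 4-(dimethylamino)pyridine) comes back to the route at 21, which is deacetylated (K2CO3, MeOH) to 22 as in step 8.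

**Further compounds**

F1 | step 4 | diethyl [(5E,10E)-4-hydroxy-2,6,10-trimethyl-12-oxododeca-5,10-dien-3-yl]phosphonate | CCOP(=O)(OCC)C(C(C)C)C(O)/C=C(\C)CCC/C(C)=C/C=O
F2 | step 4 | diethyl [(5E,10E)-2,6,10-trimethyl-4,12-dioxododeca-5,10-dien-3-yl]phosphonate | CCOP(=O)(OCC)C(C(C)C)C(=O)/C=C(\C)CCC/C(C)=C/C=O
F3 | step 6 | (1S,2E,7E,9Z)-3,7-dimethyl-10-(propan-2-yl)cyclodeca-2,7,9-trien-1-yl (2S)-2-methoxy-2-phenylacetate | C/C1=C\C=C(\C(C)C)[C@@H](OC(=O)[C@@H](OC)c2ccccc2)/C=C(\C)CCC1
F4 | step 6 | (1R,2E,7E,9Z)-3,7-dimethyl-10-(propan-2-yl)cyclodeca-2,7,9-trien-1-yl (2S)-2-methoxy-2-phenylacetate | C/C1=C\C=C(\C(C)C)[C@H](OC(=O)[C@@H](OC)c2ccccc2)/C=C(\C)CCC1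
F5 | step 8 | (1R,2S,3S,7E,9Z)-2,3-epoxy-3,7-dimethyl-10-(propan-2-yl)cyclodeca-7,9-dien-1-ol | C/C1=C\C=C(\C(C)C)[C@@H](O)[C@@H]2O[C@@]2(C)CCC1
F6 | step 8 | (1S,3S,7E,9Z)-3,7-dimethyl-10-(propan-2-yl)cyclodeca-7,9-diene-1,3-diol | C/C1=C\C=C(\C(C)C)[C@@H](O)C[C@@](C)(O)CCC1
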